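**Retrosynthetic overview**
1. Feature: in ring B (C7–O7–C11–C10–C9–C8), the chain C8–C9–C10–C11 plus one C11 methyl is a masked 2-methylfuran bonded to C7 through its free α-carbon (C8). C8 has the oxidation level of a pyranone carbonyl and C11 that of a ketal.
2. Late disconnections: C8–OH from its silyl ether; diequatorial C3–Cl/C4–Br from diaxial C3–Br/C4–Cl, then bromohydrin, upper-face epoxide and C3=C4; C1–OAc from C1–OH.
3. The second C11 methyl comes from AlMe3 cleavage of a temporary C1–O–C11 ketal tether. The tether inverts the chair of ring B, so bromide (C10) and hydride (C8) both enter from the open face.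
4. Ring B (O7–C11 bond) comes from anodic Achmatowicz ring expansion of the tertiary C7 (5-methylfuran-2-yl) carbinol. C7 comes from a chelate-controlled furyl Grignard addition to the methyl ketone.
5. Ring A comes from ring-closing metathesis after an Evans syn-aldol (C1, C6). Order of rings: A, then B, then the tether ring, which is opened again.

Key step: step 8

Numbering: ring A = C1 (OAc), C2, C3 (Cl, CH3), C4 (Br), C5, C6. Ring B = C7 (CH3), O7, C11 (two CH3), C10 (Br), C9, C8 (OH). O1 is the oxygen on C1. The target is 1R,3R,4R,6S,7S,8S,10S. The lower face of ring A carries O1 and the C6–C7 bond. The upper face of ring B carries the C7 methyl.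
Assumption: hemiketal 18 is handled as an equilibrating mixture of C11 anomers and ring–chain tautomers; one anomer is drawn.

Step 1
Reactants: 1 (S)-4-benzyloxazolidin-2-one; 2 pent-4-enoyl chloride
Product: 4 (S)-4-benzyl-3-(pent-4-enoyl)oxazolidin-2-one, via N-lithio oxazolidinone 3 (not isolated)
Conditions: n-BuLi, THF, −78 °C; then 2, −78 to 0 °C
Reagents that add atoms: none
Why: N-acylation of a lithiated oxazolidinone by an acid chloride is the standard way to an Evans imide and touches no stereocentre.

Step 2
Reactants: 5 3-methylbut-3-en-1-ol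
Product: 6 3-methylbut-3-enal
Conditions: Dess–Martin periodinane, CH2Cl2, 0 °C; filtered and used at once as a cold solution
Reagents that add atoms: none
Why: Dess–Martin oxidation is neutral and non-enolising, so the β,γ-unsaturated aldehyde should not slip into conjugation before it is consumed.

Step 3
Reactants: 4 (S)-4-benzyl-3-(pent-4-enoyl)oxazolidin-2-one; 6 3-methylbut-3-enal
Product: 8 (S)-4-benzyl-3-[(2S,3R)-2-allyl-3-hydroxy-5-methylhex-5-enoyl]oxazolidin-2-one, via dibutylboron Z-enolate 7 (not isolated)
Conditions: Bu2BOTf, Et3N, CH2Cl2, −78 to 0 °C; 6, −78 to 0 °C; H2O2, MeOH, aq NaH2PO4/Na2HPO4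
Reagents that add atoms: none
Why: Evans syn-aldol reaction, in which the Z boron enolate reacts through a chair Zimmerman–Traxler transition state on the face away from the benzyl group and so sets 6S and 1R (2S,3R in acyl numbering), a syn pair that becomes cis on ring A.

Step 4
Reactants: 8 aldol adduct
Product: 9 (S)-4-benzyl-3-[(1S,6R)-6-hydroxy-4-methylcyclohex-3-ene-1-carbonyl]oxazolidin-2-one
Conditions: second-generation Grubbs catalyst RuCl2(=CHPh)(PCy3)(H2IMes) (3 mol%), CH2Cl2, reflux
Reagents that add atoms: none
Why: Ring-closing metathesis of a monosubstituted and a 1,1-disubstituted alkene closes six-membered ring A with the trisubstituted C3=C4 bond, is driven by loss of ethene and leaves C1 and C6 untouched.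

Step 5
Reactants: 9 ring A imide
Product: 10 (1S,6R)-6-hydroxy-N-methoxy-N,4-dimethylcyclohex-3-ene-1-carboxamide
Conditions: MeONHMe·HCl, AlMe3, THF, −10 to 0 °C; aq HCl
Reagents that add atoms: N,O-dimethylhydroxylamine hydrochloride, CNOC.Cl
Why: Weinreb transamidation with the aluminium amide, assisted by the free C1 hydroxyl as its aluminium alkoxide, removes the auxiliary without epimerising C6.

Step 6
Reactants: 10 Weinreb amide
Product: 11 1-[(1S,6R)-6-hydroxy-4-methylcyclohex-3-en-1-yl]ethan-1-one
Conditions: MeMgBr (3.5 equiv), THF, −20 to 0 °C; cold aq NH4Cl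
Reagents that add atoms: methylmagnesium bromide, C[Mg]Br
Why: Grignard addition to a Weinreb amide stops at the chelated tetrahedral intermediate, so the base-sensitive cis β-hydroxy ketone is released only on the cold quench.

Step 7
Reactants: 11 β-hydroxy methyl ketone; 12 2-methylfuran
Product: 15 (1R,6S)-6-[(1S)-1-hydroxy-1-(5-methylfuran-2-yl)ethyl]-3-methylcyclohex-3-en-1-ol (1R,6S,7S), via 5-methyl-2-furyllithium 13 (not isolated), via furylmagnesium bromide 14 (not isolated)
Conditions: 12, n-BuLi, THF, 0 °C; MgBr2·OEt2; then 11, CH2Cl2–THF, −78 °C (3 equiv of 14)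
Reagents that add atoms: none
Why: Chelation-controlled Grignard addition, in which the first equivalent makes the C1 magnesium alkoxide, this ties the C7 carbonyl into a six-membered chelate cis-fused to ring A, and the next equivalent attacks the convex face (the side of H1 and H6) to set 7S.

Step 8
Reactants: 15 furan carbinol (1R,6S,7S)
Product: 18 (2S)-6-hydroxy-2-[(1S,6R)-6-hydroxy-4-methylcyclohex-3-en-1-yl]-2,6-dimethyl-2H-pyran-3(6H)-one (pyranone hemiketal), via dihydrofuran diol 16 (not isolated), via Z-enedione 17 (not isolated)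
Conditions: undivided cell, reticulated vitreous carbon anode, Pt cathode, LiClO4 (0.1 M), MeCN–H2O 9:1, 2,6-lutidine (0.2 equiv), anode held at about +1.2 V versus Ag/AgCl, 0 °C, stopped near 2 F/mol; taken on crude
Reagents that add atoms: water, O
Why: The 2,5-dialkylfuran gives up one electron at the carbon anode, the radical cation takes up water, and a second electron transfer and a second water give the 2,5-dihydroxy-2,5-dihydrofuran 16, which opens to the Z-enedione 17. The C7 hydroxyl then adds to the C11 ketone (6-exo-trig), forming the O7–C11 bond and closing ring B as the pyranone hemiketal; this is an Achmatowicz rearrangement run electrochemically, a known variant for furfuryl alcohols including tertiary ones. The only new stereocentre, C11, is a hemiketal carbon whose anomers equilibrate and which ends as a non-stereogenic CMe2 carbon, so nothing has to be controlled there, and C1, C6 and C7 are not touched. The selectivity needed is furan over the C3=C4 alkene: an electron-rich 2,5-dialkylfuran is oxidised several hundred millivolts before a trisubstituted alkene, so holding the anode just past the furan wave leaves ring A alone, which halogen-based or peracid oxidants would not guarantee. Proton reduction at the Pt cathode balances the acid made at the anode, so the acid-labile tertiary furfuryl alcohol sees a nearly neutral medium. Transient trapping by the C1 hydroxyl at C8 leads only to tautomers of the same oxidation level, which step 9 funnels into one ketal.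

Step 9
Reactants: 18 pyranone hemiketal
Product: 19 tricyclic enone ketal (1R,6S,7S,11S): 2,9-dioxabicyclo[3.3.1]non-7-en-6-one core in which O1 links C1 to C11 and ring A is cis-fused at C1–C6
Conditions: CSA (cat.), anhydrous MgSO4, CH2Cl2, rt
Reagents that add atoms: none
Why: Acid-catalysed bicycloketalisation of an Achmatowicz hemiketal, in which loss of water gives the C11 oxocarbenium ion, the C1 hydroxyl traps it in a six-membered ring, and the bridge fixes C11 as S and forces C6 and O1 into the axial positions of ring B, a fit that only the 7S carbinol allows without an inward-pointing ring A carbon.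

Step 10
Reactants: 19 tricyclic enone ketal
Product: 20 tricyclic β-bromo ketone (1R,6S,7S,10S,11S) in which Br is axial on ring B and cis to the C7 methyl
Conditions: TMSBr and MeOH (1.2 equiv each, HBr in situ), CH2Cl2, −78 to −30 °C; crude product kept cold
Reagents that add atoms: bromotrimethylsilane, C[Si](C)(C)Br
Why: Hydrobromination of an enone by conjugate addition of bromide, in which the C6–C1–O1 bridge covers the lower face of ring B so that bromide enters C10 axially from the open upper face and sets 10S, while about one equivalent of HBr in the cold leaves the far less basic C3=C4 alkene alone.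

Step 11
Reactants: 20 tricyclic β-bromo ketone
Product: 21 tricyclic bromo alcohol (1R,6S,7S,8S,10S,11S)
Conditions: NaBH4, CeCl3·7H2O, MeOH–CH2Cl2, −78 °C
Reagents that add atoms: none
Why: Luche reduction, in which the lower face of the C8 carbonyl is closed by the axial C7–C6 bond and the dioxane bridge, so hydride comes from the upper face and gives the equatorial 8S alcohol (OH on the side of C6), the epimer that also avoids a syn-axial contact with the C10 bromine, while the cold weakly basic medium spares the β-bromide.

Step 12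
Reactants: 21 tricyclic bromo alcohol
Product: 22 C8 tert-butyldimethylsilyl ether of 21
Conditions: TBSOTf, 2,6-lutidine, CH2Cl2, −40 to 0 °C
Reagents that add atoms: tert-butyldimethylsilyl triflate, CC(C)(C)[Si](C)(C)OS(=O)(=O)C(F)(F)F
Why: Silylation with a silyl triflate and a hindered pyridine base caps the hindered C8 alcohol without a base strong enough to eliminate the bromide, so the C1 and C4 hydroxyls can later be addressed alone.

Step 13
Reactants: 22 silylated tricyclic ketal
Product: 23 C1 alcohol with ring B as the 2,2,6-trimethyltetrahydropyran (1R,6S,7S,8S,10S)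
Conditions: AlMe3 (5 equiv), CH2Cl2–hexane, −20 °C to rt; aq KNaC4H4O6
Reagents that add atoms: trimethylaluminium, C[Al](C)C
Why: Alkylative ketal cleavage by AlMe3, the reaction that turns acetonides into tert-butyl ethers: the Lewis acid binds the less hindered O1, the axial C11–O1 bond breaks with help from an antiperiplanar O7 lone pair (breaking C11–O7 would leave an eight-membered oxocarbenium ion), and methyl transfer makes C11 a non-stereogenic CMe2 carbon, after which ring B flips to the chair with ring A and Br equatorial and the C8 oxygen axial.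

Step 14
Reactants: 23 C1 alcohol
Product: 24 C1 acetate of 23
Conditions: Ac2O, pyridine, DMAP (cat.), CH2Cl2, rt
Reagents that add atoms: acetic anhydride, CC(=O)OC(C)=O
Why: DMAP-catalysed acetylation meets only one free hydroxyl.

Step 15
Reactants: 24 alkene acetate
Product: 25 upper-face 3,4-epoxide (3R,4S)
Conditions: mCPBA, CH2Cl2, −10 °C
Reagents that add atoms: 3-chloroperbenzoic acid, O=C(OO)c1cccc(Cl)c1
Why: Prilezhaev epoxidation, in which the half-chair with the bulky C6 substituent equatorial has the C1 acetate axial and screening the lower face, so the peracid should add from the upper face to the only alkene left.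

Step 16
Reactants: 25 epoxide
Product: 26 trans-diaxial bromohydrin (3S,4S) having C3–Br below the ring and C4–OH above it
Conditions: TMSBr and MeOH (1.1 equiv each, HBr in situ), CH2Cl2, −78 °C
Reagents that add atoms: bromotrimethylsilane, C[Si](C)(C)Br
Why: Acid-mediated epoxide opening in which the Fürst–Plattner rule and Markovnikov polarisation agree, so bromide attacks tertiary C3 from the lower face, and the ion-paired bromide in a cold water-free medium is expected to outrun participation by the C1 acetate.

Step 17
Reactants: 26 bromohydrin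
Product: 29 trans-diaxial 3-bromo-4-chloride (3S,4S), via C4 chlorosulfite 27 (not isolated), via bromonium chloride 28 (not isolated)
Conditions: SOCl2, pyridine, CH2Cl2, −30 to 0 °C
Reagents that add atoms: thionyl chloride, O=S(Cl)Cl
Why: Chlorodehydroxylation with neighbouring-group participation, in which the axial C3 bromine is antiperiplanar to the C4 chlorosulfite and expels it to give the lower-face bromonium ion, which chloride opens in the trans-diaxial sense at C4 from above, so C4 keeps its configuration by double inversion and bromine stays below the ring.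

Step 18
Reactants: 29 diaxial 3-bromo-4-chloride
Product: 30 diequatorial 3-chloro-4-bromide (3R,4R), the C8 silyl ether of the target
Conditions: MeCN, CaCO3 (acid scavenger), sealed tube, about 100 °C
Reagents that add atoms: none
Why: Thermal diaxial-to-diequatorial rearrangement of a vicinal dihalide, known for cyclohexane bromochlorides, in which bromine slides from C3 to C4 on the lower face while chlorine slides from C4 to C3 on the upper face through a tight bromonium chloride pair; this sets 3R and 4R, removes the syn-axial C3–Br/C1–OAc contact, puts chlorine on the tertiary carbon and is favoured by a polar solvent, and recovered 29 can be heated again.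

Step 19
Reactants: 30 silyl ether
Product: 31 target CNP0251357.1 (1R,3R,4R,6S,7S,8S,10S)
Conditions: HF·pyridine, THF, 0 °C to rt
Reagents that add atoms: none
Why: Fluoride-driven desilylation under mildly acidic conditions frees the axial C8 hydroxyl without base, so the acetate, the tertiary chloride and both secondary bromides should survive.

**Compound list**
1 | (S)-4-benzyloxazolidin-2-one | O=C1N[C@@H](Cc2ccccc2)CO1 | starting material
2 | pent-4-enoyl chloride | C=CCCC(=O)Cl | starting material
3 | N-lithio-(S)-4-benzyloxazolidin-2-one | [Li]N1[C@@H](Cc2ccccc2)COC1=O | intermediate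
4 | (S)-4-benzyl-3-(pent-4-enoyl)oxazolidin-2-one | C=CCCC(=O)N1[C@@H](Cc2ccccc2)COC1=O | intermediate
5 | 3-methylbut-3-en-1-ol | CC(=C)CCO | starting material
6 | 3-methylbut-3-enal | CC(=C)CC=O | intermediate
7 | dibutylboron Z-enolate of 4 | C=CC/C=C(\OB(CCCC)CCCC)N1[C@@H](Cc2ccccc2)COC1=O | intermediate
8 | (S)-4-benzyl-3-[(2S,3R)-2-allyl-3-hydroxy-5-methylhex-5-enoyl]oxazolidin-2-one | O[C@H](CC(C)=C)[C@H](CC=C)C(=O)N1[C@@H](Cc2ccccc2)COC1=O | intermediate
9 | (S)-4-benzyl-3-[(1S,6R)-6-hydroxy-4-methylcyclohex-3-ene-1-carbonyl]oxazolidin-2-one | O[C@@H]1CC(C)=CC[C@@H]1C(=O)N1[C@@H](Cc2ccccc2)COC1=O | intermediate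
10 | (1S,6R)-6-hydroxy-N-methoxy-N,4-dimethylcyclohex-3-ene-1-carboxamide | O[C@@H]1CC(C)=CC[C@@H]1C(=O)N(C)OC | intermediate
11 | 1-[(1S,6R)-6-hydroxy-4-methylcyclohex-3-en-1-yl]ethan-1-one | O[C@@H]1CC(C)=CC[C@@H]1C(C)=O | intermediate
12 | 2-methylfuran | Cc1ccco1 | starting material
13 | 5-methyl-2-furyllithium | [Li]c1ccc(C)o1 | intermediate
14 | (5-methylfuran-2-yl)magnesium bromide | Br[Mg]c1ccc(C)o1 | intermediate
15 | (1R,6S)-6-[(1S)-1-hydroxy-1-(5-methylfuran-2-yl)ethyl]-3-methylcyclohex-3-en-1-ol (key-step precursor, C1 hydroxyl free) | O[C@@H]1CC(C)=CC[C@@H]1[C@](C)(O)c1ccc(C)o1 | intermediate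
16 | 2,5-dihydroxy-2,5-dihydrofuran from 15 (diastereomers at C8 and C11) | O[C@@H]1CC(C)=CC[C@@H]1[C@](C)(O)C1(O)C=CC(C)(O)O1 | intermediate
17 | Z-enedione (C8 and C11 ketones, C9=C10 cis) | O[C@@H]1CC(C)=CC[C@@H]1[C@](C)(O)C(=O)/C=C\C(C)=O | intermediate
18 | (2S)-6-hydroxy-2-[(1S,6R)-6-hydroxy-4-methylcyclohex-3-en-1-yl]-2,6-dimethyl-2H-pyran-3(6H)-one (key-step product; anomers equilibrate, 11R drawn) | O[C@@H]1CC(C)=CC[C@@H]1[C@]1(C)O[C@@](C)(O)C=CC1=O | intermediate
19 | tricyclic enone ketal (1R,6S,7S,11S), O1 bridging C1 and C11 | O2[C@@H]1CC(C)=CC[C@@H]1[C@]1(C)O[C@@]2(C)C=CC1=O | intermediate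
20 | tricyclic β-bromo ketone (10S) | O2[C@@H]1CC(C)=CC[C@@H]1[C@]1(C)O[C@@]2(C)[C@@H](Br)CC1=O | intermediate
21 | tricyclic bromo alcohol (8S,10S) | O2[C@@H]1CC(C)=CC[C@@H]1[C@]1(C)O[C@@]2(C)[C@@H](Br)C[C@@H]1O | intermediate
22 | C8 TBS ether of 21 | O2[C@@H]1CC(C)=CC[C@@H]1[C@]1(C)O[C@@]2(C)[C@@H](Br)C[C@@H]1O[Si](C)(C)C(C)(C)C | intermediate
23 | C1 alcohol with C11 gem-dimethyl ring B (1R,6S,7S,8S,10S) | O[C@@H]1CC(C)=CC[C@@H]1[C@]1(C)OC(C)(C)[C@@H](Br)C[C@@H]1O[Si](C)(C)C(C)(C)C | intermediate
24 | C1 acetate of 23 | CC(=O)O[C@@H]1CC(C)=CC[C@@H]1[C@]1(C)OC(C)(C)[C@@H](Br)C[C@@H]1O[Si](C)(C)C(C)(C)C | intermediate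
25 | upper-face 3,4-epoxide (3R,4S) | CC(=O)O[C@@H]1C[C@@]2(C)O[C@H]2C[C@@H]1[C@]1(C)OC(C)(C)[C@@H](Br)C[C@@H]1O[Si](C)(C)C(C)(C)C | intermediate
26 | diaxial bromohydrin (3S,4S) | CC(=O)O[C@@H]1C[C@](C)(Br)[C@@H](O)C[C@@H]1[C@]1(C)OC(C)(C)[C@@H](Br)C[C@@H]1O[Si](C)(C)C(C)(C)C | intermediate
27 | C4 chlorosulfite of 26 | CC(=O)O[C@@H]1C[C@](C)(Br)[C@@H](OS(=O)Cl)C[C@@H]1[C@]1(C)OC(C)(C)[C@@H](Br)C[C@@H]1O[Si](C)(C)C(C)(C)C | intermediate
28 | lower-face C3–C4 bromonium chloride | CC(=O)O[C@@H]1C[C@]2(C)[Br+][C@@H]2C[C@@H]1[C@]1(C)OC(C)(C)[C@@H](Br)C[C@@H]1O[Si](C)(C)C(C)(C)C.[Cl-] | intermediate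
29 | diaxial 3-bromo-4-chloride (3S,4S) | CC(=O)O[C@@H]1C[C@](C)(Br)[C@@H](Cl)C[C@@H]1[C@]1(C)OC(C)(C)[C@@H](Br)C[C@@H]1O[Si](C)(C)C(C)(C)C | intermediate
30 | diequatorial 3-chloro-4-bromide (3R,4R), C8 TBS ether of the target | CC(=O)O[C@@H]1C[C@@](C)(Cl)[C@H](Br)C[C@@H]1[C@]1(C)OC(C)(C)[C@@H](Br)C[C@@H]1O[Si](C)(C)C(C)(C)C | intermediate
31 | CNP0251357.1 (1R,3R,4R,6S,7S,8S,10S) | CC(=O)O[C@@H]1C[C@@](C)(Cl)[C@H](Br)C[C@@H]1[C@]1(C)OC(C)(C)[C@@H](Br)C[C@@H]1O | target

Total steps: 19. Longest linear sequence: 18 (steps 1 and 3 to 19; step 2 runs in parallel).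

**Steps most likely to fail**

First, step 18. The halogen interchange may stall at an unfavourable equilibrium, or thermal loss of HBr from the tertiary bromide may outrun it. The fallback sets out from 24 and comes back at 30, and it builds the diequatorial pattern by substitution instead of rearrangement.
- Upper-face dihydroxylation of 24 (OsO4 cat., NMO) should give the cis-3,4-diol F1.
- SOCl2 and Et3N convert it into the cyclic sulfite F2, and RuCl3 (cat.) with NaIO4 into the cyclic sulfate F3.
- LiBr in THF opens the sulfate by SN2 at secondary C4 from the lower face to the lithium C3-sulfate C4-bromide F4.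
- Catalytic H2SO4 in wet THF hydrolyses this to the diequatorial bromohydrin F5.
- Base-free SOCl2 in Et2O then turns the tertiary alcohol into the chloride with retention by ion-pair collapse (SNi). The lower face is closed by the axial C1 acetate, so this gives 30.

Second, step 13. Ionisation of the ketal may be slow next to the electron-withdrawing C10 bromide. The tether may then simply reclose, or the oxocarbenium ion may lose a proton before methyl is transferred. The fallback sets out from 22 and comes back at 24.
- Acetolysis (Ac2O, TMSOTf cat., −20 °C), known for bridged ketals and anhydro sugars, opens the tether irreversibly to the C1,C11-diacetate F6.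
- Me2Zn with TMSOTf replaces the tertiary α-acetoxy ether group by methyl and gives 24 directly, so step 14 is not needed.

Third, step 8. Filming of the anode by furan-derived polymer, drift of the potential into alkene oxidation, or over-oxidation of the product may erode the electrolysis. The fallback sets out from 15 and comes back at 18.
- Sensitised photooxygenation (O2, tetraphenylporphyrin, visible light, CH2Cl2, −78 °C) adds singlet oxygen across the furan in a [4+2] sense to give the furan endoperoxide F7. This is much faster than the ene reaction at a trisubstituted alkene.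
- Me2S reduces F7 to the Z-enedione 17, which closes to 18.

**Further compounds**
F1 | step 18 | upper-face cis-3,4-diol (3R,4S) | CC(=O)O[C@@H]1C[C@@](C)(O)[C@@H](O)C[C@@H]1[C@]1(C)OC(C)(C)[C@@H](Br)C[C@@H]1O[Si](C)(C)C(C)(C)C
F2 | step 18 | 3,4-cyclic sulfite | CC(=O)O[C@@H]1C[C@@]2(C)OS(=O)O[C@H]2C[C@@H]1[C@]1(C)OC(C)(C)[C@@H](Br)C[C@@H]1O[Si](C)(C)C(C)(C)C
F3 | step 18 | 3,4-cyclic sulfate | CC(=O)O[C@@H]1C[C@@]2(C)OS(=O)(=O)O[C@H]2C[C@@H]1[C@]1(C)OC(C)(C)[C@@H](Br)C[C@@H]1O[Si](C)(C)C(C)(C)C
F4 | step 18 | lithium C3-sulfate C4-bromide | CC(=O)O[C@@H]1C[C@@](C)(OS(=O)(=O)[O-])[C@H](Br)C[C@@H]1[C@]1(C)OC(C)(C)[C@@H](Br)C[C@@H]1O[Si](C)(C)C(C)(C)C.[Li+]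
F5 | step 18 | diequatorial bromohydrin (C3–OH above, C4–Br below) | CC(=O)O[C@@H]1C[C@@](C)(O)[C@H](Br)C[C@@H]1[C@]1(C)OC(C)(C)[C@@H](Br)C[C@@H]1O[Si](C)(C)C(C)(C)C
F6 | step 13 | C1,C11-diacetate (C11 anomers) | CC(=O)O[C@@H]1CC(C)=CC[C@@H]1[C@]1(C)OC(C)(OC(C)=O)[C@@H](Br)C[C@@H]1O[Si](C)(C)C(C)(C)C
F7 | step 8 | furan endoperoxide (diastereomers at C8 and C11) | O[C@@H]1CC(C)=CC[C@@H]1[C@](C)(O)C12C=CC(C)(OO1)O2
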